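**Retrosynthetic overview**
- Last bonds: seven O-benzyl groups fall by hydrogenolysis, and the ester C(=O)–O bond on C3 is closed by Mitsunobu inversion of the tribenzyl derivative of commercial (R)-danshensu, which gives the (S)-hydroxy acid unit.
- Cyclobutane (the only ring of the target): C1–C2 and C3–C4 are formed in one operation by an amine-catalysed polar formal [2+2] between the caffeic-type enal (C1, C4) and 4-hydroxycinnamyl alcohol (C2, C3). The coumaric half is taken at the alcohol oxidation level so that C3 is nucleophilic, the caffeic half at the aldehyde level so that C4 is electrophilic and C1 epimerisable.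
- Feature that makes this possible: the free para-hydroxyl of the aryl ring on C2 (O–ring–C2=C3 is a vinylogous enol that relays through a p-quinone methide), and the cis-1,3 relation of the carboxyl carbons on C1 and C3, which lets CHO and CH2OH close a lactol bridge (3-oxabicyclo[3.1.1]heptane) that traps the all-trans ring.
- Ring order: cyclobutane, then the temporary oxane (lactol) ring, which the next step opens by oxidation; after that C1 is masked as benzyl ester and the CH2OH on C3 is raised to the acid.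

Key step: step 3

Remark: ring atoms are called C1 (free carboxyl), C2 (4-hydroxyphenyl), C3 (ester carboxyl) and C4 (3,4-dihydroxyphenyl) throughout, also in the names of intermediates; the hydroxy acid unit of the target is (S), opposite to commercial (R)-danshensu, so the ester is closed with inversion.

**Route**

Step 1
Reactants: 1 3,4-bis(benzyloxy)benzaldehyde; 2 (triphenyl-λ5-phosphanylidene)acetaldehyde
Product: 3 (2E)-3-[3,4-bis(benzyloxy)phenyl]prop-2-enal
Conditions: toluene, 80 °C (1.05 equiv of 2)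
Reagents that add atoms: none
Why: Wittig olefination with a stabilised formylmethylene ylide, a reagent class that gives E-enals from aryl aldehydes.

Step 2
Reactants: 4 methyl (2E)-3-(4-hydroxyphenyl)prop-2-enoate
Product: 5 4-[(1E)-3-hydroxyprop-1-en-1-yl]phenol
Conditions: i-Bu2AlH (3.5 equiv), THF/toluene, −78 to 0 °C; aq. KNaC4H4O6 work-up
Reagents that add atoms: none
Why: 1,2-reduction of the conjugated ester to the allylic alcohol by the aluminium hydride, the first equivalent being consumed by the phenol, with the E-alkene left untouched.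

Step 3
Reactants: 3 (2E)-3-[3,4-bis(benzyloxy)phenyl]prop-2-enal; 5 4-[(1E)-3-hydroxyprop-1-en-1-yl]phenol (1.5 equiv)
Product: 8 (1R,5S,6R,7S)-6-[3,4-bis(benzyloxy)phenyl]-7-(4-hydroxyphenyl)-3-oxabicyclo[3.1.1]heptan-2-ol (both epimers at the lactol carbon), via quinone methide enamine 6 (not isolated), via hydroxy aldehyde 7 (not isolated)
Conditions: (R)-2-[diphenyl(trimethylsilyloxy)methyl]pyrrolidine (20 mol%), PhCO2H (20 mol%), H2O (3 equiv), EtOAc, 4 °C to rt
Reagents that add atoms: none
Why: Proposed new method: the secondary amine turns 3 into an (E)-iminium ion, the alkene carbon of 5 that becomes C3 adds to its β-carbon (C4) in a vinylogous Friedel–Crafts (Michael) step in which the para-hydroxyl pushes and benzoate carries the proton, and the enamine carbon (C1) of the resulting p-quinone methide 6 then adds 1,6 to the methide carbon (C2), which restores the phenol and closes the ring before hydrolysis to 7 and lactol formation. The closest known reaction type is the amine-catalysed iminium–enamine formal [2+2] cycloaddition of enals with vinylogous π-donors such as 2-vinylpyrroles, together with its hemiacetal-trapped variant using hydroxymethyl nitroalkenes and the enamine 1,6-addition of aldehydes to p-quinone methides; a 4-hydroxystyrene has not been used as the two-carbon partner. The cyclobutane closes 4-exo-trig and the oxane ring of the lactol 6-exo-trig. C4 is set by the catalyst, whose CPh2OSiMe3 group covers the Si face of the β-carbon so that C3 enters from the Re face; C3 is set in the same bond formation through an open transition state with CH2OH anti to the aryl group of the iminium ion and is proof-read by the reversibility of this step; C2 and C1 take the positions trans to their neighbours in the ring closure, C1 remaining epimerisable through the enamine; the lactol carbon forms as a mixture that step 4 removes. The step needs C-attack through the alkene carbon (the extended para position) in place of attack at an ortho carbon or at oxygen, and ring closure in place of a proton shift in 6 to the open-chain styrene: the alkene carbon is the least hindered site of high HOMO density, O-attack is reversible, and the enamine is held within bonding distance of the methide carbon. The lactol needs CHO on C1 and CH2OH on C3 cis, which is their relation in the all-trans ring, so this closure, a consequence of the cis-1,3 carboxyl carbons of the target, takes the product out of the reversible steps.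

Step 4
Reactants: 8 (1R,5S,6R,7S)-6-[3,4-bis(benzyloxy)phenyl]-7-(4-hydroxyphenyl)-3-oxabicyclo[3.1.1]heptan-2-ol
Product: 9 (1R,2S,3S,4R)-4-[3,4-bis(benzyloxy)phenyl]-3-(hydroxymethyl)-2-(4-hydroxyphenyl)cyclobutane-1-carboxylic acid
Conditions: NaClO2, NaH2PO4, 2-methyl-2-butene (excess), t-BuOH/THF/H2O, 0 °C to rt
Reagents that add atoms: sodium chlorite, [Na+].[O-]Cl=O
Why: Pinnick oxidation acting on the open-chain hydroxy aldehyde tautomer that lactol 8 holds in ring–chain equilibrium (the aldehyde met as 7 in step 3), with the alkene as scavenger for hypochlorous acid so that the free phenol should survive; no stereocentre is touched, and the carboxylate can no longer leave as an enolate, which makes the cyclobutane permanent.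

Step 5
Reactants: 9 (1R,2S,3S,4R)-4-[3,4-bis(benzyloxy)phenyl]-3-(hydroxymethyl)-2-(4-hydroxyphenyl)cyclobutane-1-carboxylic acid
Product: 10 benzyl (1R,2S,3S,4R)-2-[4-(benzyloxy)phenyl]-4-[3,4-bis(benzyloxy)phenyl]-3-(hydroxymethyl)cyclobutane-1-carboxylate
Conditions: BnBr (2.2 equiv), K2CO3 (2.2 equiv), DMF, 0 °C to rt
Reagents that add atoms: benzyl bromide, BrCc1ccccc1
Why: O-alkylation (Williamson type) of the carboxylate and the phenolate, the only two groups that K2CO3 deprotonates, so that the primary alcohol stays free and the two carboxyl carbons are told apart.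

Step 6
Reactants: 10 benzyl (1R,2S,3S,4R)-2-[4-(benzyloxy)phenyl]-4-[3,4-bis(benzyloxy)phenyl]-3-(hydroxymethyl)cyclobutane-1-carboxylate
Product: 11 (1R,2S,3S,4R)-2-[4-(benzyloxy)phenyl]-4-[3,4-bis(benzyloxy)phenyl]cyclobutane-1,3-dicarboxylic acid 1-benzyl ester
Conditions: TEMPO (20 mol%), PhI(OAc)2 (2.2 equiv), MeCN/H2O (1:1), rt
Reagents that add atoms: water, O
Why: oxoammonium-mediated oxidation (TEMPO with PhI(OAc)2) of the primary alcohol through the aldehyde hydrate to the acid under nearly neutral conditions that leave benzyl ethers and the benzyl ester alone, C3 lying alpha to the transient aldehyde but already in the favoured trans position.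

Step 7
Reactants: 12 sodium (2R)-3-(3,4-dihydroxyphenyl)-2-hydroxypropanoate
Product: 13 benzyl (2R)-3-[3,4-bis(benzyloxy)phenyl]-2-hydroxypropanoate
Conditions: BnBr (3.3 equiv), K2CO3 (2.5 equiv), DMF, rt, under argon
Reagents that add atoms: benzyl bromide, BrCc1ccccc1
Why: O-alkylation (Williamson type) of the carboxylate and the two phenolates, while the secondary alcohol is not acidic enough to react and the stereocentre is not touched.

Step 8
Reactants: 11 (1R,2S,3S,4R)-2-[4-(benzyloxy)phenyl]-4-[3,4-bis(benzyloxy)phenyl]cyclobutane-1,3-dicarboxylic acid 1-benzyl ester; 13 benzyl (2R)-3-[3,4-bis(benzyloxy)phenyl]-2-hydroxypropanoate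
Product: 14 1-benzyl 3-[(2S)-1-(benzyloxy)-3-[3,4-bis(benzyloxy)phenyl]-1-oxopropan-2-yl] (1R,2R,3S,4S)-2-[4-(benzyloxy)phenyl]-4-[3,4-bis(benzyloxy)phenyl]cyclobutane-1,3-dicarboxylate
Conditions: PPh3, diisopropyl azodicarboxylate, THF/toluene, 0 °C to rt
Reagents that add atoms: none
Why: Mitsunobu esterification, in which the carboxylate of 11 displaces the oxyphosphonium group of 13 by SN2, so that the (2R)-alcohol gives the (2S)-ester of the target with inversion.

Step 9
Reactants: 14 1-benzyl 3-[(2S)-1-(benzyloxy)-3-[3,4-bis(benzyloxy)phenyl]-1-oxopropan-2-yl] (1R,2R,3S,4S)-2-[4-(benzyloxy)phenyl]-4-[3,4-bis(benzyloxy)phenyl]cyclobutane-1,3-dicarboxylate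
Product: 15 (1R,2R,3S,4S)-3-{[(1S)-1-carboxy-2-(3,4-dihydroxyphenyl)ethoxy]carbonyl}-4-(3,4-dihydroxyphenyl)-2-(4-hydroxyphenyl)cyclobutane-1-carboxylic acid
Conditions: H2 (1 atm), Pd/C (10%), THF/MeOH, rt
Reagents that add atoms: none
Why: hydrogenolysis of the five benzyl ethers and two benzyl esters on palladium, which should leave the aryl-substituted cyclobutane, the secondary alkyl ester and all five stereocentres untouched.

**Compound list**

1 | 3,4-bis(benzyloxy)benzaldehyde | O=Cc1ccc(OCc2ccccc2)c(OCc2ccccc2)c1 | starting material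
2 | (triphenyl-λ5-phosphanylidene)acetaldehyde | O=CC=P(c1ccccc1)(c1ccccc1)c1ccccc1 | starting material
3 | (2E)-3-[3,4-bis(benzyloxy)phenyl]prop-2-enal | O=C/C=C/c1ccc(OCc2ccccc2)c(OCc2ccccc2)c1 | intermediate
4 | methyl (2E)-3-(4-hydroxyphenyl)prop-2-enoate | COC(=O)/C=C/c1ccc(O)cc1 | starting material
5 | 4-[(1E)-3-hydroxyprop-1-en-1-yl]phenol | OC/C=C/c1ccc(O)cc1 | intermediate
6 | 4-[(2S,3S,4E)-3-[3,4-bis(benzyloxy)phenyl]-5-{(2R)-2-[diphenyl(trimethylsilyloxy)methyl]pyrrolidin-1-yl}-2-(hydroxymethyl)pent-4-en-1-ylidene]cyclohexa-2,5-dien-1-one (quinone methide enamine; not isolated) | O=C1C=CC(=C[C@H](CO)[C@H](/C=C/N2CCC[C@@H]2C(c2ccccc2)(c2ccccc2)O[Si](C)(C)C)c2ccc(OCc3ccccc3)c(OCc3ccccc3)c2)C=C1 | intermediate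
7 | (1R,2S,3S,4R)-4-[3,4-bis(benzyloxy)phenyl]-3-(hydroxymethyl)-2-(4-hydroxyphenyl)cyclobutane-1-carbaldehyde (hydroxy aldehyde; open form of lactol 8; not isolated) | O=C[C@@H]1[C@@H](c2ccc(O)cc2)[C@H](CO)[C@H]1c1ccc(OCc2ccccc2)c(OCc2ccccc2)c1 | intermediate
8 | (1R,5S,6R,7S)-6-[3,4-bis(benzyloxy)phenyl]-7-(4-hydroxyphenyl)-3-oxabicyclo[3.1.1]heptan-2-ol (lactol carbon unspecified) | OC5[C@@H]1[C@@H](c2ccc(O)cc2)[C@H](CO5)[C@H]1c1ccc(OCc2ccccc2)c(OCc2ccccc2)c1 | intermediate
9 | (1R,2S,3S,4R)-4-[3,4-bis(benzyloxy)phenyl]-3-(hydroxymethyl)-2-(4-hydroxyphenyl)cyclobutane-1-carboxylic acid | O=C(O)[C@@H]1[C@@H](c2ccc(O)cc2)[C@H](CO)[C@H]1c1ccc(OCc2ccccc2)c(OCc2ccccc2)c1 | intermediate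
10 | benzyl (1R,2S,3S,4R)-2-[4-(benzyloxy)phenyl]-4-[3,4-bis(benzyloxy)phenyl]-3-(hydroxymethyl)cyclobutane-1-carboxylate | O=C(OCc1ccccc1)[C@@H]1[C@@H](c2ccc(OCc3ccccc3)cc2)[C@H](CO)[C@H]1c1ccc(OCc2ccccc2)c(OCc2ccccc2)c1 | intermediate
11 | (1R,2S,3S,4R)-2-[4-(benzyloxy)phenyl]-4-[3,4-bis(benzyloxy)phenyl]cyclobutane-1,3-dicarboxylic acid 1-benzyl ester | O=C(OCc1ccccc1)[C@@H]1[C@@H](c2ccc(OCc3ccccc3)cc2)[C@H](C(=O)O)[C@H]1c1ccc(OCc2ccccc2)c(OCc2ccccc2)c1 | intermediate
12 | sodium (2R)-3-(3,4-dihydroxyphenyl)-2-hydroxypropanoate | O[C@H](Cc1ccc(O)c(O)c1)C(=O)[O-].[Na+] | starting material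
13 | benzyl (2R)-3-[3,4-bis(benzyloxy)phenyl]-2-hydroxypropanoate | O[C@H](Cc1ccc(OCc2ccccc2)c(OCc2ccccc2)c1)C(=O)OCc1ccccc1 | intermediate
14 | 1-benzyl 3-[(2S)-1-(benzyloxy)-3-[3,4-bis(benzyloxy)phenyl]-1-oxopropan-2-yl] (1R,2R,3S,4S)-2-[4-(benzyloxy)phenyl]-4-[3,4-bis(benzyloxy)phenyl]cyclobutane-1,3-dicarboxylate | O=C(OCc1ccccc1)[C@@H]1[C@@H](c2ccc(OCc3ccccc3)cc2)[C@H](C(=O)O[C@@H](Cc2ccc(OCc3ccccc3)c(OCc3ccccc3)c2)C(=O)OCc2ccccc2)[C@H]1c1ccc(OCc2ccccc2)c(OCc2ccccc2)c1 | intermediate
15 | (1R,2R,3S,4S)-3-{[(1S)-1-carboxy-2-(3,4-dihydroxyphenyl)ethoxy]carbonyl}-4-(3,4-dihydroxyphenyl)-2-(4-hydroxyphenyl)cyclobutane-1-carboxylic acid | O=C(O)[C@@H]1[C@@H](c2ccc(O)cc2)[C@H](C(=O)O[C@@H](Cc2ccc(O)c(O)c2)C(=O)O)[C@H]1c1ccc(O)c(O)c1 | target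

**Count**

Total steps: 9. Longest linear sequence: 7 steps (2, 3, 4, 5, 6, 8, 9; the same length from 1 through step 1).

**Steps most likely to fail**

1. Step 3 (proposed new method). What may go wrong: alkylation of the phenol at an ortho carbon or at oxygen in place of the alkene carbon; a proton shift in the quinone methide that ends at the open-chain styrene before the ring closes; weak facial control in the C3–C4 bond formation. The fallback uses known chemistry (azomethine ylide cycloaddition, then contraction of the pyrrolidine to the cyclobutane); it sets out from 1 and comes back to the route at 11. Aldehyde 1 is condensed with tert-butyl glycinate (MgSO4, Et3N, CH2Cl2) to the imine tert-butyl N-[(E)-3,4-bis(benzyloxy)benzylidene]glycinate F1. Commercial (E)-4-hydroxycinnamic acid is benzylated twice (BnBr, K2CO3, DMF) to benzyl (2E)-3-[4-(benzyloxy)phenyl]prop-2-enoate F2. An exo-selective catalytic (3+2) cycloaddition of the metal-bound ylide of F1 with F2 (Cu(MeCN)4PF6 with a chiral bisphosphine, Et3N, toluene; ligand enantiomer chosen for the adduct shown) should give 4-benzyl 2-tert-butyl (2S,3S,4R,5R)-3-[4-(benzyloxy)phenyl]-5-[3,4-bis(benzyloxy)phenyl]pyrrolidine-2,4-dicarboxylate F3, in which the two aryl groups are cis. Nitrogen extrusion with PhI(OH)OTs and ammonium carbamate in CF3CH2OH at 80 °C (through the 1,1-diazene and a short-lived 1,4-diradical, with retention) should join C3 to C4 and give 1-benzyl 3-tert-butyl (1R,2R,3R,4S)-2-[4-(benzyloxy)phenyl]-4-[3,4-bis(benzyloxy)phenyl]cyclobutane-1,3-dicarboxylate F4. KOt-Bu (0.3 equiv) in t-BuOH/THF at 0 °C should then epimerise the tert-butyl ester carbon, which is cis to both aryl groups, to the all-trans diester 1-benzyl 3-tert-butyl (1R,2R,3S,4S)-2-[4-(benzyloxy)phenyl]-4-[3,4-bis(benzyloxy)phenyl]cyclobutane-1,3-dicarboxylate F5. CF3CO2H in CH2Cl2 finally removes the tert-butyl group and gives 11.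

2. Step 8. What may go wrong: slow attack of the hindered cyclobutane carboxylate on the oxyphosphonium ion, so that β-elimination to the benzyl cinnamate or incomplete inversion takes over. The fallback sets out from 13 and comes back to the route at 14. Alcohol 13 is converted with (CF3SO2)2O and 2,6-lutidine in CH2Cl2 at −78 °C into benzyl (2R)-3-[3,4-bis(benzyloxy)phenyl]-2-{[(trifluoromethyl)sulfonyl]oxy}propanoate F6. Acid 11 is then stirred with Cs2CO3 and F6 in DMF at 0 °C, so that its carboxylate displaces the triflate by SN2 with inversion and gives 14.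

3. Step 4. What may go wrong: ring chlorination of the free phenol by hypochlorous acid, and slow oxidation because the bridged lactol opens only to a small extent. The fallback sets out from 8 and comes back to the route at 9. The closed lactol is oxidised with Pr4N[RuO4] (5 mol%) and N-methylmorpholine N-oxide (CH2Cl2, 4 Å sieves) to the lactone (1R,5S,6R,7S)-6-[3,4-bis(benzyloxy)phenyl]-7-(4-hydroxyphenyl)-3-oxabicyclo[3.1.1]heptan-2-one F7. LiOH in THF/H2O followed by careful acidification with aqueous NaH2PO4 opens the strained lactone and gives 9.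

**Further compounds**

F1 | step 3 | tert-butyl N-[(E)-3,4-bis(benzyloxy)benzylidene]glycinate | CC(C)(C)OC(=O)C/N=C/c1ccc(OCc2ccccc2)c(OCc2ccccc2)c1
F2 | step 3 | benzyl (2E)-3-[4-(benzyloxy)phenyl]prop-2-enoate | O=C(/C=C/c1ccc(OCc2ccccc2)cc1)OCc1ccccc1
F3 | step 3 | 4-benzyl 2-tert-butyl (2S,3S,4R,5R)-3-[4-(benzyloxy)phenyl]-5-[3,4-bis(benzyloxy)phenyl]pyrrolidine-2,4-dicarboxylate | O=C(OCc1ccccc1)[C@@H]1[C@@H](c2ccc(OCc3ccccc3)cc2)[C@@H](C(=O)OC(C)(C)C)N[C@H]1c1ccc(OCc2ccccc2)c(OCc2ccccc2)c1
F4 | step 3 | 1-benzyl 3-tert-butyl (1R,2R,3R,4S)-2-[4-(benzyloxy)phenyl]-4-[3,4-bis(benzyloxy)phenyl]cyclobutane-1,3-dicarboxylate | O=C(OCc1ccccc1)[C@@H]1[C@@H](c2ccc(OCc3ccccc3)cc2)[C@@H](C(=O)OC(C)(C)C)[C@H]1c1ccc(OCc2ccccc2)c(OCc2ccccc2)c1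
F5 | step 3 | 1-benzyl 3-tert-butyl (1R,2R,3S,4S)-2-[4-(benzyloxy)phenyl]-4-[3,4-bis(benzyloxy)phenyl]cyclobutane-1,3-dicarboxylate | O=C(OCc1ccccc1)[C@@H]1[C@@H](c2ccc(OCc3ccccc3)cc2)[C@H](C(=O)OC(C)(C)C)[C@H]1c1ccc(OCc2ccccc2)c(OCc2ccccc2)c1
F6 | step 8 | benzyl (2R)-3-[3,4-bis(benzyloxy)phenyl]-2-{[(trifluoromethyl)sulfonyl]oxy}propanoate | O=S(=O)(O[C@H](Cc1ccc(OCc2ccccc2)c(OCc2ccccc2)c1)C(=O)OCc1ccccc1)C(F)(F)F
F7 | step 4 | (1R,5S,6R,7S)-6-[3,4-bis(benzyloxy)phenyl]-7-(4-hydroxyphenyl)-3-oxabicyclo[3.1.1]heptan-2-one | O=C5[C@@H]1[C@@H](c2ccc(O)cc2)[C@H](CO5)[C@H]1c1ccc(OCc2ccccc2)c(OCc2ccccc2)c1
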